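## Retrosynthetic overview

1. Numbering used throughout: four-membered ring C1–C5–C6–C10; ring A = C1–C5 (C2 OAc, C4 OH and CH3-15); ring B = C6–C10 (C8 OTig, C10 CH3-14); lactone O–C6, C7=C11, C12=O; C13 = CH2OAc.
2. Target ⇐ triol (both acetates last) ⇐ butenolide ⇐ 1,2-dioxine from singlet-oxygen [4+2] addition to the diene C6=C7–C11=C12H2. Enabling feature: the lactone O–C6 and the C12 carbonyl oxygen are 1,4-related across C7=C11 (an endoperoxide retron), and C6 is the sp2 carbon shared by ring B and the cis-fused four-membered ring, so oxygen can reach it only from the convex face.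
3. Diene ⇐ Suzuki coupling at C7 of an α-iodoenone; ring B ⇐ aldol condensation of a C8 methyl ketone onto the C6 cyclobutanone, whose oxygen leaves as water.
4. Quaternary C10 ⇐ two convex-face enolate alkylations (2-methylallyl, then methyl); four-membered ring ⇐ dichloroketene [2+2] on a cyclopentene, anti to two silyloxy groups; ring A ⇐ (S)-4-silyloxycyclopentenone + MeLi.
5. Order of ring formation: ring A (purchased), four-membered ring, ring B, 1,2-dioxine (temporary), lactone.

Key step: step 15

Remark on the chemistry: the SMILES is read as cis-syn-cis, with H1, H5, O6 and CH3-14 on one face of the four-membered ring and rings A and B on the other; 2-OAc, 4-OH and 8-OTig are exo (convex faces), CH3-15 is endo; configuration 1R,2S,4R,5R,6R,8S,10R in the numbering above.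

## Route

Step 1
Reactants: 1 (S)-4-(tert-butyldimethylsilyloxy)cyclopent-2-en-1-one
Product: 2 (1R,4S)-4-(tert-butyldimethylsilyloxy)-1-methylcyclopent-2-en-1-ol (OH cis to OTBS)
Conditions: MeLi, Et2O, −78 °C
Reagents that add atoms: methyllithium, [Li]C
Why: 1,2-addition of the hard organolithium to the enone carbonyl should take place on the face opposite to the γ-silyloxy group, which sets C4 with its hydroxyl cis to the C2 oxygen and CH3-15 trans to it.

Step 2
Reactants: 2 (1R,4S)-4-(tert-butyldimethylsilyloxy)-1-methylcyclopent-2-en-1-ol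
Product: 3 (1R,4S)-4-(tert-butyldimethylsilyloxy)-1-methyl-1-(triethylsilyloxy)cyclopent-2-ene
Conditions: TESOTf, 2,6-lutidine, CH2Cl2, −78 → 0 °C
Reagents that add atoms: triethylsilyl trifluoromethanesulfonate, CC[Si](CC)(CC)OS(=O)(=O)C(F)(F)F
Why: silyl triflate silylation of the tertiary allylic alcohol masks the only free hydroxyl before the ketene and enolate steps.

Step 3
Reactants: 3 (1R,4S)-4-(tert-butyldimethylsilyloxy)-1-methyl-1-(triethylsilyloxy)cyclopent-2-ene
Product: 4 10,10-dichlorocyclobutanone (ring A fused to the four-membered ring; C6 ketone; 2-OTBS and 4-OTES exo; CH3-15 endo; H1 and H5 cis)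
Conditions: Cl3CCOCl, activated Zn dust, Et2O, ultrasound, 15–25 °C
Reagents that add atoms: dichloroketene, ClC(Cl)=C=O (made in the flask from trichloroacetyl chloride, ClC(=O)C(Cl)(Cl)Cl, and Zn)
Why: thermal [2+2] ketene–alkene cycloaddition in which the ketene should enter on the ring face that carries only CH3-15 (anti to both silyloxy groups) with its bulky CCl2 end bonding to C1 and its carbonyl carbon to C5 next to the quaternary C4, which sets C1 and C5 cis.

Step 4
Reactants: 4 10,10-dichlorocyclobutanone
Product: 5 parent cyclobutanone (C6 ketone, C10 H2; 2-OTBS and 4-OTES exo)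
Conditions: Zn dust, NH4Cl, MeOH, rt
Reagents that add atoms: none
Why: reductive dechlorination of the α,α-dichloroketone by zinc should leave the ketone, both silyl ethers and the ring stereocentres untouched.

Step 5
Reactants: 5 parent cyclobutanone; 6 3-bromo-2-methylprop-1-ene
Product: 7 10-(2-methylallyl)cyclobutanone (exo-allyl epimer drawn; the C10 configuration is of no consequence)
Conditions: LiN(iPr)2, THF, −78 °C; then 6, DMPU, −78 → −30 °C
Reagents that add atoms: none
Why: enolate alkylation in which the cyclobutanone can enolise only toward C10 (an enolate toward the ring-fusion carbon C5 would put a double bond at the 4/5 fusion) and the lithium enolate is allylated by SN2 on its convex face.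

Step 6
Reactants: 7 10-(2-methylallyl)cyclobutanone
Product: 8 10-methyl-10-(2-methylallyl)cyclobutanone (CH3-14 exo, 2-methylallyl endo on the side of ring A; 10R)
Conditions: LiN(iPr)2, THF, −78 °C; then MeI, DMPU, −78 → 0 °C
Reagents that add atoms: iodomethane, CI
Why: a second enolisation at C10 gives a planar enolate that iodomethane should alkylate from the convex (exo) face, which sets the quaternary C10 with CH3-14 exo and pushes the 2-methylallyl chain into the endo position.

Step 7
Reactants: 8 10-methyl-10-(2-methylallyl)cyclobutanone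
Product: 9 1,4-diketone (C6 cyclobutanone and C8 methyl ketone; C7 is the ketone methyl)
Conditions: O3, CH2Cl2/MeOH, −78 °C; then Me2S, −78 °C → rt
Reagents that add atoms: ozone, [O-][O+]=O
Why: ozonolysis with reductive work-up cleaves the only C=C bond and unveils the methyl ketone.

Step 8
Reactants: 9 1,4-diketone
Product: 10 tricyclic enone (ring B closed: C8 ketone, C6=C7; cis-syn-cis)
Conditions: KOH, MeOH, 50 °C
Reagents that add atoms: none
Why: intramolecular aldol condensation in which the methyl-ketone enolate (C7) attacks the strained, highly electrophilic cyclobutanone carbon C6 from the concave side dictated by the endo tether and E1cB loss of water gives the enone, closing ring B cis-syn-cis without a new stereocentre.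

Step 9
Reactants: 10 tricyclic enone
Product: 11 7-iodo enone
Conditions: I2, pyridine, CH2Cl2, 0 °C → rt
Reagents that add atoms: iodine, II
Why: iodine–pyridine α-iodination of the enone (conjugate addition of pyridine, iodination of the enolate, elimination) places a coupling handle on C7.

Step 10
Reactants: 12 2-bromoprop-2-en-1-ol
Product: 13 (2-bromoallyloxy)(tert-butyl)dimethylsilane
Conditions: TBSCl, imidazole, DMF, rt
Reagents that add atoms: tert-butyldimethylsilyl chloride, C[Si](C)(Cl)C(C)(C)C
Why: standard silylation of the primary allylic alcohol.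

Step 11
Reactants: 13 (2-bromoallyloxy)(tert-butyl)dimethylsilane
Product: 14 2-[3-(tert-butyldimethylsilyloxy)prop-1-en-2-yl]-4,4,5,5-tetramethyl-1,3,2-dioxaborolane
Conditions: B2pin2, PdCl2(PPh3)2, PPh3, KOPh, toluene, 50 °C
Reagents that add atoms: bis(pinacolato)diboron, CC1(C)OB(OC1(C)C)B1OC(C)(C)C(C)(C)O1
Why: Miyaura borylation of the 1,1-disubstituted alkenyl bromide should give the alkenyl boronate without touching the allylic silyl ether.

Step 12
Reactants: 11 7-iodo enone; 14 alkenyl boronate
Product: 15 cross-conjugated dienone (C8 ketone, C6=C7, C11=C12H2, C13 OTBS)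
Conditions: PdCl2(dppf), Cs2CO3, DMF/H2O, 40 °C
Reagents that add atoms: none
Why: Suzuki–Miyaura coupling of the α-iodoenone with the alkenyl boronate attaches C11 with C12 and C13 to C7.

Step 13
Reactants: 15 cross-conjugated dienone
Product: 16 endo allylic alcohol (C8 hydroxyl on the concave face; 8-epi)
Conditions: NaBH4, CeCl3·7H2O, MeOH, −40 °C
Reagents that add atoms: none
Why: Luche 1,2-reduction in which hydride should reach C8 from the convex face of ring B, so the hydroxyl ends on the concave side, opposite to the target configuration.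

Step 14
Reactants: 16 endo allylic alcohol; 17 tiglic acid, (E)-2-methylbut-2-enoic acid
Product: 18 8-O-tigloyl diene (8S; tiglate exo)
Conditions: PPh3, DIAD, toluene, 0 °C → rt
Reagents that add atoms: none
Why: Mitsunobu esterification with inversion, the carboxylate displacing the activated endo hydroxyl by SN2 from the open convex face, which sets C8 and installs the tiglate; the fully substituted C6 end of the allyl unit disfavours substitution with allylic shift.

Step 15
Reactants: 18 8-O-tigloyl diene
Product: 19 6,12-epidioxide (3,6-dihydro-1,2-dioxine: O–C6 and O–C12; C7=C11)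
Conditions: O2, tetraphenylporphyrin (cat.), CH2Cl2, visible light, −20 °C
Reagents that add atoms: dioxygen (as singlet oxygen), O=O
Why: Sensitised singlet oxygen should add as a two-electron component across the s-cis conformer of the diene C6=C7–C11=C12 in a suprafacial [4+2] cycloaddition that forms O–C6 and O–C12 together and moves the double bond to C7=C11. The closest known reaction type is the singlet-oxygen [4+2] cycloaddition of 1,3-dienes to 3,6-dihydro-1,2-dioxines, the usual entry to 4-hydroxy-enals and butenolides. The one ring closed is the six-membered 1,2-dioxine, formed by concerted [4+2] cycloaddition. The one new stereocentre, C6, is controlled by the ring system: C6 is the junction of ring B and the four-membered ring, so oxygen can bond only from the convex face, since the other mode would require a trans-fused bicyclo[3.2.0]heptane and would meet ring A. The step needs [4+2] selectivity over the ene reaction, dioxetane formation and attack at the tiglate; the substrate secures it because the only allylic hydrogens of the tetrasubstituted C6=C7 bond are H5 (abstraction would give a cyclobutene at the ring fusion) and H8 (on the concave face), and the tiglate alkene is electron-poor. One reagent, O2, thus delivers both lactone oxygens to C6 and C12 and places the butenolide double bond.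

Step 16
Reactants: 19 6,12-epidioxide
Product: 22 tris-silylated butenolide (C2 OTBS; C4 OTES; C13 OTBS; C8 OTig), via hydroxy-enal 20 (not isolated), via lactol 21 (not isolated)
Conditions: Et3N (cat.), CH2Cl2, 0 °C → rt; then Pr4N[RuO4] (cat.), NMO, 4 Å MS, rt
Reagents that add atoms: none
Why: Kornblum–DeLaMare fragmentation (the amine removes a C12 proton and the O–O bond breaks) gives the γ-hydroxy-enal, which closes to the lactol through the C6 hydroxyl, and Ley–Griffith oxidation of the lactol gives the butenolide without touching C6.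

Step 17
Reactants: 22 tris-silylated butenolide
Product: 23 triol (C2 OH, C4 OH, C13 OH; C8 OTig)
Conditions: HF·pyridine, pyridine, THF, 0 °C → rt
Reagents that add atoms: none
Why: fluoride-mediated desilylation should cleave the primary, secondary and tertiary silyl ethers while the tiglate and the butenolide are stable to buffered HF.

Step 18
Reactants: 23 triol
Product: 24 target, (1R,2S,4R,5R,6R,8S,10R)-2,13-diacetoxy-4-hydroxy-8-tigloyloxy-7(11)-en-6,12-olide
Conditions: Ac2O, pyridine, CH2Cl2, 0 °C → rt
Reagents that add atoms: acetic anhydride, CC(=O)OC(C)=O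
Why: acylation with acetic anhydride/pyridine should esterify the primary C13 and secondary C2 hydroxyls and leave the hindered tertiary C4 hydroxyl free.

## Compound list

1 | (S)-4-(tert-butyldimethylsilyloxy)cyclopent-2-en-1-one | C1=CC(=O)C[C@@H]1O[Si](C)(C)C(C)(C)C | starting material
2 | (1R,4S)-4-(tert-butyldimethylsilyloxy)-1-methylcyclopent-2-en-1-ol | C1=C[C@](C)(O)C[C@@H]1O[Si](C)(C)C(C)(C)C | intermediate
3 | (1R,4S)-4-(tert-butyldimethylsilyloxy)-1-methyl-1-(triethylsilyloxy)cyclopent-2-ene | C1=C[C@](C)(O[Si](CC)(CC)CC)C[C@@H]1O[Si](C)(C)C(C)(C)C | intermediate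
4 | 10,10-dichlorocyclobutanone (rings A + four-membered; 2-OTBS, 4-OTES exo; CH3-15 endo) | ClC1(Cl)[C@@H]2[C@@H](O[Si](C)(C)C(C)(C)C)C[C@@](C)(O[Si](CC)(CC)CC)[C@@H]2C1=O | intermediate
5 | parent cyclobutanone (C10 H2) | C1[C@@H]2[C@@H](O[Si](C)(C)C(C)(C)C)C[C@@](C)(O[Si](CC)(CC)CC)[C@@H]2C1=O | intermediate
6 | 3-bromo-2-methylprop-1-ene | C=C(C)CBr | starting material
7 | 10-(2-methylallyl)cyclobutanone (exo-allyl epimer) | C=C(C)C[C@H]1[C@@H]2[C@@H](O[Si](C)(C)C(C)(C)C)C[C@@](C)(O[Si](CC)(CC)CC)[C@@H]2C1=O | intermediate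
8 | 10-methyl-10-(2-methylallyl)cyclobutanone (CH3-14 exo) | C=C(C)C[C@]1(C)[C@@H]2[C@@H](O[Si](C)(C)C(C)(C)C)C[C@@](C)(O[Si](CC)(CC)CC)[C@@H]2C1=O | intermediate
9 | 1,4-diketone (C6 cyclobutanone, C8 methyl ketone) | CC(=O)C[C@]1(C)[C@@H]2[C@@H](O[Si](C)(C)C(C)(C)C)C[C@@](C)(O[Si](CC)(CC)CC)[C@@H]2C1=O | intermediate
10 | tricyclic enone (C8 ketone, C6=C7; cis-syn-cis) | O=C1C[C@]2(C)[C@@H]3[C@@H](O[Si](C)(C)C(C)(C)C)C[C@@](C)(O[Si](CC)(CC)CC)[C@@H]3C2=C1 | intermediate
11 | 7-iodo enone | O=C1C[C@]2(C)[C@@H]3[C@@H](O[Si](C)(C)C(C)(C)C)C[C@@](C)(O[Si](CC)(CC)CC)[C@@H]3C2=C1I | intermediate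
12 | 2-bromoprop-2-en-1-ol | OCC(Br)=C | starting material
13 | (2-bromoallyloxy)(tert-butyl)dimethylsilane | C=C(Br)CO[Si](C)(C)C(C)(C)C | intermediate
14 | 2-[3-(tert-butyldimethylsilyloxy)prop-1-en-2-yl]-4,4,5,5-tetramethyl-1,3,2-dioxaborolane | C=C(CO[Si](C)(C)C(C)(C)C)B1OC(C)(C)C(C)(C)O1 | intermediate
15 | cross-conjugated dienone | O=C1C[C@]2(C)[C@@H]3[C@@H](O[Si](C)(C)C(C)(C)C)C[C@@](C)(O[Si](CC)(CC)CC)[C@@H]3C2=C1C(=C)CO[Si](C)(C)C(C)(C)C | intermediate
16 | endo allylic alcohol (8-epi) | O[C@@H]1C[C@]2(C)[C@@H]3[C@@H](O[Si](C)(C)C(C)(C)C)C[C@@](C)(O[Si](CC)(CC)CC)[C@@H]3C2=C1C(=C)CO[Si](C)(C)C(C)(C)C | intermediate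
17 | tiglic acid, (E)-2-methylbut-2-enoic acid | C/C=C(\C)C(O)=O | starting material
18 | 8-O-tigloyl diene (8S) | C/C=C(\C)C(=O)O[C@H]1C[C@]2(C)[C@@H]3[C@@H](O[Si](C)(C)C(C)(C)C)C[C@@](C)(O[Si](CC)(CC)CC)[C@@H]3C2=C1C(=C)CO[Si](C)(C)C(C)(C)C | intermediate
19 | 6,12-epidioxide (1,2-dioxine) | C/C=C(\C)C(=O)O[C@H]1C[C@]2(C)[C@@H]3[C@@H](O[Si](C)(C)C(C)(C)C)C[C@@](C)(O[Si](CC)(CC)CC)[C@@H]3[C@@]23OOCC(CO[Si](C)(C)C(C)(C)C)=C13 | intermediate
20 | γ-hydroxy-enal (C6 OH, C12 aldehyde cis to C6) | C/C=C(\C)C(=O)O[C@H]1C[C@]2(C)[C@@H]3[C@@H](O[Si](C)(C)C(C)(C)C)C[C@@](C)(O[Si](CC)(CC)CC)[C@@H]3[C@]2(O)/C1=C(\C=O)CO[Si](C)(C)C(C)(C)C | intermediate (not isolated)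
21 | lactol (C12 epimers) | C/C=C(\C)C(=O)O[C@H]1C[C@]2(C)[C@@H]3[C@@H](O[Si](C)(C)C(C)(C)C)C[C@@](C)(O[Si](CC)(CC)CC)[C@@H]3[C@@]23OC(O)C(CO[Si](C)(C)C(C)(C)C)=C13 | intermediate (not isolated)
22 | tris-silylated butenolide | C/C=C(\C)C(=O)O[C@H]1C[C@]2(C)[C@@H]3[C@@H](O[Si](C)(C)C(C)(C)C)C[C@@](C)(O[Si](CC)(CC)CC)[C@@H]3[C@@]23OC(=O)C(CO[Si](C)(C)C(C)(C)C)=C13 | intermediate
23 | triol | C/C=C(\C)C(=O)O[C@H]1C[C@]2(C)[C@@H]3[C@@H](O)C[C@@](C)(O)[C@@H]3[C@@]23OC(=O)C(CO)=C13 | intermediate
24 | target, CNP0210373.1 | C/C=C(\C)C(=O)O[C@H]1C[C@]2(C)[C@@H]3[C@@H](OC(C)=O)C[C@@](C)(O)[C@@H]3[C@@]23OC(=O)C(COC(C)=O)=C13 | target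

## Step count and risks

Total step count: 18. Longest linear sequence: 16 steps (steps 1–9 and 12–18, from compound 1).

**Step 3.** The ketene may bond with the opposite orientation (carbonyl carbon at C1), may add on the oxygenated face, or may react sluggishly because two allylic silyloxy groups deactivate the alkene.

**Step 15.** Singlet oxygen may be diverted into an ene reaction or a dioxetane at the tetrasubstituted C6=C7 bond, or the s-cis diene conformer may be too poorly populated for the [4+2] addition. The fallback sets out from 18 and returns at 22, building the two C–O bonds stepwise.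
- OsO4 (cat.)/NMO should dihydroxylate the least hindered 1,1-disubstituted C11=C12 bond to the C11,C12-diol F1.
- TEMPO/NaOCl/NaClO2 should oxidise the primary C12 hydroxyl to the α-hydroxy acid F2.
- Re2O7 (cat.) should shift the tertiary allylic hydroxyl from C11 to C6 through the perrhenate ester (convex face only); the cis hydroxy acid then lactonises to 22.

**Step 14.** The hindered endo hydroxyl with the weakly acidic tiglic acid may give elimination to the cyclopentadiene or substitution with allylic shift instead of clean inversion. The fallback sets out from 16 and returns at 18, separating inversion from acylation.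
- Mitsunobu reaction with the more acidic 4-nitrobenzoic acid gives the inverted 4-nitrobenzoate F3.
- K2CO3/MeOH gives the exo allylic alcohol F4.
- Yamaguchi esterification of F4 with 17 (2,4,6-trichlorobenzoyl chloride, Et3N, DMAP) gives 18.

Further compounds
F1 | step 15 | C11,C12-diol (C11 epimers) | C/C=C(\C)C(=O)O[C@H]1C[C@]2(C)[C@@H]3[C@@H](O[Si](C)(C)C(C)(C)C)C[C@@](C)(O[Si](CC)(CC)CC)[C@@H]3C2=C1C(O)(CO)CO[Si](C)(C)C(C)(C)C
F2 | step 15 | α-hydroxy acid (C11 epimers) | C/C=C(\C)C(=O)O[C@H]1C[C@]2(C)[C@@H]3[C@@H](O[Si](C)(C)C(C)(C)C)C[C@@](C)(O[Si](CC)(CC)CC)[C@@H]3C2=C1C(O)(CO[Si](C)(C)C(C)(C)C)C(O)=O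
F3 | step 14 | inverted 4-nitrobenzoate (C8) | O=C(O[C@H]1C[C@]2(C)[C@@H]3[C@@H](O[Si](C)(C)C(C)(C)C)C[C@@](C)(O[Si](CC)(CC)CC)[C@@H]3C2=C1C(=C)CO[Si](C)(C)C(C)(C)C)c1ccc(cc1)[N+](=O)[O-]
F4 | step 14 | exo allylic alcohol (C8) | O[C@H]1C[C@]2(C)[C@@H]3[C@@H](O[Si](C)(C)C(C)(C)C)C[C@@](C)(O[Si](CC)(CC)CC)[C@@H]3C2=C1C(=C)CO[Si](C)(C)C(C)(C)C
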